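**Retrosynthetic overview**
- Eurycomalin A comes from hydrolysis of the one methyl ester in an acid–ester 7,7'-biaryl.
- The C7–C7' bond is made last-but-one by a carboxylate-directed, norbornene-relayed meta C–H arylation: the free acid of one half directs, the 7-iodo methyl ester of the other half is the aryl donor.
- Acid half: 2-bromophenol → para-iodination → methoxycarbonylation → asymmetric Heck/Tsuji–Trost annulation with isoprene → saponification.
- Iodide half: 4-iodophenol → methoxycarbonylation → ortho-iodination → ortho-bromination → iodine-selective asymmetric annulation with isoprene → Br-to-I exchange.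
- Ring order: each dihydrofuran ring is closed on its own benzene ring before the halves are joined; no ring is formed after the coupling.

Assumption: the hand of the TY-Phos-type ligand that gives the 2S centre is fixed in a trial run (chiral HPLC, rotation against known (S)-fomannoxin acid), and the same hand is used in both annulations. Isoprene is counted as a starting material; CO and methanol are reagents.

**Step 1**
Reactants: 1 2-bromophenol
Product: 2 2-bromo-4-iodophenol
Conditions: NIS (1.05 equiv), TsOH·H2O (10 mol %), MeCN, 0 °C to rt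
Reagents that add atoms: N-iodosuccinimide (NIS), O=C1CCC(=O)N1I
Why: Electrophilic aromatic iodination; the hydroxyl group sends the bulky iodinating agent to the free para position.

**Step 2**
Reactants: 2 2-bromo-4-iodophenol
Product: 3 methyl 3-bromo-4-hydroxybenzoate
Conditions: PdCl2(PPh3)2 (2 mol %), CO (1 atm), Et3N (2 equiv), MeOH, 55 °C
Reagents that add atoms: carbon monoxide, [C-]#[O+]; methanol, CO
Why: Palladium-catalysed methoxycarbonylation (Heck carbonylation); zerovalent palladium adds to C–I far faster than to C–Br, so only the para position becomes the ester.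

**Step 3**
Reactants: 3 methyl 3-bromo-4-hydroxybenzoate; 4 isoprene (2-methylbuta-1,3-diene, 4 equiv)
Product: 5 methyl (2S)-2-(prop-1-en-2-yl)-2,3-dihydro-1-benzofuran-5-carboxylate
Conditions: Pd2(dba)3·CHCl3 (2.5 mol %), TY-Phos-type chiral sulfinamide phosphine (10 mol %), K2CO3 (2 equiv), toluene, 90 °C, sealed tube
Reagents that add atoms: none
Why: Asymmetric Heck/Tsuji–Trost heteroannulation of a 1,3-diene (enantioselective Larock-type annulation): the aryl–palladium adds to the unsubstituted vinyl end of isoprene, and ligand-controlled attack of the phenoxide on the inner terminus of the 2-methyl-π-allyl palladium closes the ring and sets C2 as S.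

**Step 4**
Reactants: 5 methyl (2S)-2-(prop-1-en-2-yl)-2,3-dihydro-1-benzofuran-5-carboxylate
Product: 6 (2S)-2-(prop-1-en-2-yl)-2,3-dihydro-1-benzofuran-5-carboxylic acid ((S)-fomannoxin acid)
Conditions: LiOH·H2O (3 equiv), THF/MeOH/H2O, 40 °C; then 1 M HCl to pH 3, 0 °C
Reagents that add atoms: lithium hydroxide, [Li+].[OH-]
Why: Ester saponification; C2 has no acidic hydrogen and the allylic ether is stable to hydroxide, so the stereocentre is kept.

**Step 5**
Reactants: 7 4-iodophenol
Product: 8 methyl 4-hydroxybenzoate
Conditions: Pd(OAc)2 (1 mol %), Xantphos (1.5 mol %), CO (1 atm), Et3N (2 equiv), MeOH, 65 °C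
Reagents that add atoms: carbon monoxide, [C-]#[O+]; methanol, CO
Why: Palladium-catalysed methoxycarbonylation of an aryl iodide; in methanol the acyl–palladium is trapped by the solvent faster than by the free phenol.

**Step 6**
Reactants: 8 methyl 4-hydroxybenzoate
Product: 9 methyl 4-hydroxy-3-iodobenzoate
Conditions: NIS (1.05 equiv), TFA (0.3 equiv), MeCN, rt
Reagents that add atoms: N-iodosuccinimide (NIS), O=C1CCC(=O)N1I
Why: Electrophilic aromatic iodination; para is blocked, hydroxyl (ortho) and ester (meta) both direct to C3, and the first iodine slows a second substitution.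

**Step 7**
Reactants: 9 methyl 4-hydroxy-3-iodobenzoate
Product: 10 methyl 3-bromo-4-hydroxy-5-iodobenzoate
Conditions: NBS (1.05 equiv), iPr2NH (10 mol %), CH2Cl2, 0 °C
Reagents that add atoms: N-bromosuccinimide (NBS), O=C1CCC(=O)N1Br
Why: Amine-catalysed ortho-bromination of a phenol (electrophilic aromatic substitution); C5 is the only activated position left, and the mild non-acidic medium avoids loss of iodine.

**Step 8**
Reactants: 10 methyl 3-bromo-4-hydroxy-5-iodobenzoate; 4 isoprene (4 equiv)
Product: 11 methyl (2S)-7-bromo-2-(prop-1-en-2-yl)-2,3-dihydro-1-benzofuran-5-carboxylate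
Conditions: Pd2(dba)3·CHCl3 (2.5 mol %), same chiral ligand (10 mol %), K2CO3 (2 equiv), toluene, 65 °C, stopped at full conversion of 10
Reagents that add atoms: none
Why: The same asymmetric Heck/Tsuji–Trost heteroannulation at lower temperature, where oxidative addition occurs only at C–I; phenoxide attack on the π-allyl palladium sets C2 as S and the untouched C–Br becomes C7–Br.

**Step 9**
Reactants: 11 methyl (2S)-7-bromo-2-(prop-1-en-2-yl)-2,3-dihydro-1-benzofuran-5-carboxylate
Product: 12 methyl (2S)-7-iodo-2-(prop-1-en-2-yl)-2,3-dihydro-1-benzofuran-5-carboxylate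
Conditions: CuI (10 mol %), trans-N,N'-dimethylcyclohexane-1,2-diamine (20 mol %), NaI (2 equiv), 1,4-dioxane, 110 °C
Reagents that add atoms: sodium iodide, [Na+].[I-]
Why: Copper-catalysed aromatic Finkelstein reaction; exchange at C7 is driven by precipitation of NaBr and leaves ester, alkene and C2 alone.

**Step 10**
Reactants: 6 (2S)-2-(prop-1-en-2-yl)-2,3-dihydro-1-benzofuran-5-carboxylic acid (1.3 equiv); 12 methyl (2S)-7-iodo-2-(prop-1-en-2-yl)-2,3-dihydro-1-benzofuran-5-carboxylate (1.0 equiv)
Product: 13 (2S,2'S)-5'-(methoxycarbonyl)-2,2'-di(prop-1-en-2-yl)-2,2',3,3'-tetrahydro-[7,7'-bi-1-benzofuran]-5-carboxylic acid (acid on the ring from 6, methyl ester on the ring from 12)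
Conditions: Pd(OAc)2 (10 mol %), 3-acetamido-5-(trifluoromethyl)pyridin-2-ol (20 mol %), methyl bicyclo[2.2.1]hept-2-ene-2-carboxylate (1.5 equiv), AgOAc (2.5 equiv), HFIP, 90 °C
Reagents that add atoms: none
Why: Proposed new method: carboxylate-directed, norbornene-relayed meta C–H arylation of a benzoic acid. The carboxylate of 6 brings divalent palladium to the unhindered ortho C6–H; the strained alkene inserts and passes the metal to the neighbouring C7–H, the only free meta position (C3a is substituted), giving an aryl–norbornyl palladacycle; oxidative addition of iodide 12 to tetravalent palladium and C–C reductive elimination make the C7–C7' bond; β-carbon elimination releases the norbornene and protonation frees C6, with AgOAc taking up the iodide. Closest known reaction type: Catellani-type (palladium/norbornene) meta C–H arylation of phenylacetic acids and anilides with aryl iodides, together with carboxylate-directed ortho C–H arylation of benzoic acids; the relay has not been shown from a benzoic acid or on a dihydrobenzofuran. The cycle stays between divalent and tetravalent palladium, so the allylic aryl ethers (which zerovalent palladium could ionise) and both stereocentres are not touched.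

**Step 11**
Reactants: 13 (2S,2'S)-5'-(methoxycarbonyl)-2,2'-di(prop-1-en-2-yl)-2,2',3,3'-tetrahydro-[7,7'-bi-1-benzofuran]-5-carboxylic acid
Product: 14 Eurycomalin A, (2S,2'S)-2,2'-di(prop-1-en-2-yl)-2,2',3,3'-tetrahydro-[7,7'-bi-1-benzofuran]-5,5'-dicarboxylic acid
Conditions: LiOH·H2O (4 equiv), THF/MeOH/H2O, 40 °C; then 1 M HCl to pH 3, 0 °C
Reagents that add atoms: lithium hydroxide, [Li+].[OH-]
Why: Ester saponification; neither stereocentre is epimerisable under hydroxide and the cold, mild acidification leaves the isopropenyl groups intact.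

**Compound list**
1 | 2-bromophenol | Oc1ccccc1Br | starting material
2 | 2-bromo-4-iodophenol | Oc1ccc(I)cc1Br | intermediate
3 | methyl 3-bromo-4-hydroxybenzoate | COC(=O)c1ccc(O)c(Br)c1 | intermediate
4 | isoprene (2-methylbuta-1,3-diene) | C=CC(C)=C | starting material
5 | methyl (2S)-2-(prop-1-en-2-yl)-2,3-dihydro-1-benzofuran-5-carboxylate | C=C(C)[C@@H]1Cc2cc(C(=O)OC)ccc2O1 | intermediate
6 | (2S)-2-(prop-1-en-2-yl)-2,3-dihydro-1-benzofuran-5-carboxylic acid | C=C(C)[C@@H]1Cc2cc(C(=O)O)ccc2O1 | intermediate
7 | 4-iodophenol | Oc1ccc(I)cc1 | starting material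
8 | methyl 4-hydroxybenzoate | COC(=O)c1ccc(O)cc1 | intermediate
9 | methyl 4-hydroxy-3-iodobenzoate | COC(=O)c1ccc(O)c(I)c1 | intermediate
10 | methyl 3-bromo-4-hydroxy-5-iodobenzoate | COC(=O)c1cc(Br)c(O)c(I)c1 | intermediate
11 | methyl (2S)-7-bromo-2-(prop-1-en-2-yl)-2,3-dihydro-1-benzofuran-5-carboxylate | C=C(C)[C@@H]1Cc2cc(C(=O)OC)cc(Br)c2O1 | intermediate
12 | methyl (2S)-7-iodo-2-(prop-1-en-2-yl)-2,3-dihydro-1-benzofuran-5-carboxylate | C=C(C)[C@@H]1Cc2cc(C(=O)OC)cc(I)c2O1 | intermediate
13 | (2S,2'S)-5'-(methoxycarbonyl)-2,2'-di(prop-1-en-2-yl)-2,2',3,3'-tetrahydro-[7,7'-bi-1-benzofuran]-5-carboxylic acid | C=C(C)[C@@H]1Cc2cc(C(=O)O)cc(-c3cc(C(=O)OC)cc4c3O[C@H](C(=C)C)C4)c2O1 | intermediate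
14 | Eurycomalin A, (2S,2'S)-2,2'-di(prop-1-en-2-yl)-2,2',3,3'-tetrahydro-[7,7'-bi-1-benzofuran]-5,5'-dicarboxylic acid | C=C(C)[C@@H]1Cc2cc(C(=O)O)cc(-c3cc(C(=O)O)cc4c3O[C@H](C(=C)C)C4)c2O1 | target

**Step count**
Total steps: 11. Longest linear sequence: 7 (steps 5 to 11); the other arm is 6 (steps 1 to 4, then 10 and 11).

**Three steps most likely to fail, with fallbacks**

Step 10 (the new relay arylation). The risks are direct ortho arylation at C6, palladation from the ether side leading to the C6-aryl isomer, and palladium chemistry at the isopropenyl groups. The fallback uses known chemistry and sets out from bromide 11. Miyaura borylation (B2pin2, Pd(dppf)Cl2, KOAc, dioxane, 80 °C) gives methyl (2S)-2-(prop-1-en-2-yl)-7-(4,4,5,5-tetramethyl-1,3,2-dioxaborolan-2-yl)-2,3-dihydro-1-benzofuran-5-carboxylate F1. Suzuki–Miyaura coupling of F1 with iodide 12 (Pd(OAc)2, SPhos, K3PO4, THF/H2O, 40 °C, kept mild so that zerovalent palladium does not open the allylic ether) gives dimethyl (2S,2'S)-2,2'-di(prop-1-en-2-yl)-2,2',3,3'-tetrahydro-[7,7'-bi-1-benzofuran]-5,5'-dicarboxylate F2. Double saponification (LiOH, then HCl) comes back to the route at 14.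

Step 8 (iodine-selective asymmetric annulation next to a C–Br bond). The risks are further reaction of the product at C–Br and lower ee with the hindered, iodide-derived system. The fallback replaces the π-allyl palladium ring closure by an epoxide-based one and sets out from 3. Ortho C-prenylation of its sodium phenoxide (NaH, 1-bromo-3-methylbut-2-ene, toluene, rt) gives methyl 3-bromo-4-hydroxy-5-(3-methylbut-2-en-1-yl)benzoate F3. Shi asymmetric epoxidation (fructose-derived ketone of the hand that gives the R epoxide, Oxone (2KHSO5·KHSO4·K2SO4), K2CO3 buffer, MeCN/dimethoxymethane/H2O, 0 °C) gives methyl 3-bromo-5-{[(2R)-3,3-dimethyloxiran-2-yl]methyl}-4-hydroxybenzoate F4. In the same basic medium the phenoxide opens F4 (5-exo, inversion) to methyl (2S)-7-bromo-2-(2-hydroxypropan-2-yl)-2,3-dihydro-1-benzofuran-5-carboxylate F5. Dehydration toward the methyl group with Burgess reagent (toluene, 70 °C) comes back to the route at 11.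

Step 9 (halogen exchange). The risks are incomplete exchange giving an inseparable bromide/iodide mixture and slow ester demethylation by iodide at 110 °C. The fallback goes through a tin intermediate and sets out from 11. Palladium-catalysed stannylation (Me3SnSnMe3, Pd(PPh3)4, toluene, 90 °C) gives methyl (2S)-2-(prop-1-en-2-yl)-7-(trimethylstannyl)-2,3-dihydro-1-benzofuran-5-carboxylate F6. Ipso-iododestannylation (I2, 1.0 equiv, CH2Cl2, −40 °C, faster than any addition to the alkene) comes back to the route at 12.

**Further compounds**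
F1 | step 10 | methyl (2S)-2-(prop-1-en-2-yl)-7-(4,4,5,5-tetramethyl-1,3,2-dioxaborolan-2-yl)-2,3-dihydro-1-benzofuran-5-carboxylate | C=C(C)[C@@H]1Cc2cc(C(=O)OC)cc(B3OC(C)(C)C(C)(C)O3)c2O1
F2 | step 10 | dimethyl (2S,2'S)-2,2'-di(prop-1-en-2-yl)-2,2',3,3'-tetrahydro-[7,7'-bi-1-benzofuran]-5,5'-dicarboxylate | C=C(C)[C@@H]1Cc2cc(C(=O)OC)cc(-c3cc(C(=O)OC)cc4c3O[C@H](C(=C)C)C4)c2O1
F3 | step 8 | methyl 3-bromo-4-hydroxy-5-(3-methylbut-2-en-1-yl)benzoate | COC(=O)c1cc(Br)c(O)c(CC=C(C)C)c1
F4 | step 8 | methyl 3-bromo-5-{[(2R)-3,3-dimethyloxiran-2-yl]methyl}-4-hydroxybenzoate | COC(=O)c1cc(Br)c(O)c(C[C@H]2OC2(C)C)c1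
F5 | step 8 | methyl (2S)-7-bromo-2-(2-hydroxypropan-2-yl)-2,3-dihydro-1-benzofuran-5-carboxylate | CC(C)(O)[C@@H]1Cc2cc(C(=O)OC)cc(Br)c2O1
F6 | step 9 | methyl (2S)-2-(prop-1-en-2-yl)-7-(trimethylstannyl)-2,3-dihydro-1-benzofuran-5-carboxylate | C=C(C)[C@@H]1Cc2cc(C(=O)OC)cc([Sn](C)(C)C)c2O1
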